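**Retrosynthetic overview** (icetexane numbering: ring A = C1–C5, C10; ring B = C5–C10, C20; ring C = C8, C9, C11–C14; C18 = methyl, C19 = lactone carbonyl)
1. Endgame: the hydroxyquinone comes from an 11,12,14‑trimethoxyarene (oxidative demethylation, then O12‑dealkylation), and C1–OH from a reagent‑controlled reduction of the C1 enone.
2. Ring B is closed late by a one‑carbon annulation: HC(OMe)3 supplies C20 between the C10 silyl enol ether and arene C9 (Mukaiyama addition, Friedel–Crafts, loss of MeOH), which also places the C10=C20 double bond.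
3. Key disconnection: C2–C3 and C4–C5 by an intramolecular Diels–Alder reaction of the 2‑silyloxydiene C2=C1–C10=C5 with a methacrylate hung on the C6 enol oxygen, giving ring A, the lactone, and C4 and C5 at once. The enabling feature is that quaternary C4 has its carboxyl carbon C19 tied to O–C6 in a five‑membered enol lactone, with C6 bonded to C5 and C1 carrying oxygen.
4. The triene comes from the arene and 5‑methylfurfuryl alcohol: Friedel–Crafts (C7–C8), singlet‑oxygen opening of the furan to the C1…C6 ene‑dione, enol esterification, silylation.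
5. Ring order: C (arene, bought) → A + lactone (step 7) → B (step 8) → quinone.

Key step: step 7

Assumption: the route is written for whichever enantiomer of the oxazaborolidinium salt delivers the (4S,5R) adduct.

**Step 1**
Reactants: 1 1,2,4‑trimethoxybenzene; 2 acetone
Product: 3 2‑(2,3,6‑trimethoxyphenyl)propan‑2‑ol
Conditions: n‑BuLi, TMEDA, THF, 0 °C; then acetone, −78 °C to rt
Reagents that add atoms: acetone, CC(C)=O
Why: Directed ortho‑lithiation at C3, the site flanked by two methoxy groups, followed by 1,2‑addition of the aryllithium to acetone.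

**Step 2**
Reactants: 3 2‑(2,3,6‑trimethoxyphenyl)propan‑2‑ol
Product: 4 2‑isopropyl‑1,3,4‑trimethoxybenzene
Conditions: Et3SiH, TFA, CH2Cl2, 0 °C
Reagents that add atoms: none
Why: Ionic hydrogenation; the tertiary benzylic cation formed in TFA is trapped by hydride from the silane.

**Step 3**
Reactants: 4 2‑isopropyl‑1,3,4‑trimethoxybenzene; 5 (5‑methylfuran‑2‑yl)methanol
Product: 6 2‑methyl‑5‑[(3‑isopropyl‑2,4,5‑trimethoxyphenyl)methyl]furan
Conditions: Bi(OTf)3 (5 mol %), excess 4, MeNO2, 0 °C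
Reagents that add atoms: (5‑methylfuran‑2‑yl)methanol, Cc1ccc(CO)o1
Why: Friedel–Crafts alkylation by the furfuryl cation at the arene position para to the 3‑methoxy and ortho to the 1‑methoxy group (the future C8); the 2,5‑disubstituted furan cannot self‑condense at an α‑position.

**Step 4**
Reactants: 6 2‑methyl‑5‑[(3‑isopropyl‑2,4,5‑trimethoxyphenyl)methyl]furan; 7 dioxygen
Product: 10 (3E)‑1‑(3‑isopropyl‑2,4,5‑trimethoxyphenyl)hex‑3‑ene‑2,5‑dione, via furan endoperoxide 8 (not isolated), via Z‑ene‑dione 9 (not isolated)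
Conditions: O2, hν (visible), tetraphenylporphyrin (cat.), CH2Cl2, −78 °C; Me2S, −78 °C to rt; then I2 (2 mol %), rt
Reagents that add atoms: dioxygen, O=O
Why: [4+2] addition of singlet oxygen to the furan and reduction of the endoperoxide should unmask the Z‑ene‑1,4‑dione; iodine‑catalysed equilibration should then give the more stable E isomer, which is needed so that C6 sits outside on the later diene and so that base cannot trigger an aldol ring closure.

**Step 5**
Reactants: 10 (3E)‑1‑(3‑isopropyl‑2,4,5‑trimethoxyphenyl)hex‑3‑ene‑2,5‑dione; 11 methacryloyl chloride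
Product: 12 (1Z,3E)‑1‑(3‑isopropyl‑2,4,5‑trimethoxyphenyl)‑5‑oxohexa‑1,3‑dien‑2‑yl 2‑methylprop‑2‑enoate
Conditions: KN(SiMe3)2, THF, −78 °C; then methacryloyl chloride, −78 to −40 °C
Reagents that add atoms: methacryloyl chloride, CC(=C)C(Cl)=O
Why: Kinetic deprotonation at the benzylic C7 methylene (the most acidic site, flanked by aryl and the C6 carbonyl) and O‑acylation of the potassium enolate should give the Z‑enol ester (ketone enolate O‑acylation).

**Step 6**
Reactants: 12 (1Z,3E)‑1‑(3‑isopropyl‑2,4,5‑trimethoxyphenyl)‑5‑oxohexa‑1,3‑dien‑2‑yl 2‑methylprop‑2‑enoate; 13 triisopropylsilyl triflate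
Product: 14 (1Z,3E)‑1‑(3‑isopropyl‑2,4,5‑trimethoxyphenyl)‑5‑(triisopropylsilyloxy)hexa‑1,3,5‑trien‑2‑yl 2‑methylprop‑2‑enoate
Conditions: TIPSOTf, Et3N, CH2Cl2, 0 °C
Reagents that add atoms: triisopropylsilyl triflate, CC(C)[Si](OS(=O)(=O)C(F)(F)F)(C(C)C)C(C)C
Why: Soft enolization of the methyl ketone, the only enolizable position left, and O‑silylation should give the cross‑conjugated 2‑silyloxydiene.

**Step 7**
Reactants: 14 (1Z,3E)‑1‑(3‑isopropyl‑2,4,5‑trimethoxyphenyl)‑5‑(triisopropylsilyloxy)hexa‑1,3,5‑trien‑2‑yl 2‑methylprop‑2‑enoate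
Product: 15 (3Z,3aR,7aS)‑3‑[(3‑isopropyl‑2,4,5‑trimethoxyphenyl)methylidene]‑7a‑methyl‑5‑(triisopropylsilyloxy)‑3a,6,7,7a‑tetrahydro‑2‑benzofuran‑1(3H)‑one (icetexane 4S,5R; methyl cis to H‑5)
Conditions: o‑tolyl‑CBS‑oxazaborolidine·Tf2NH (20 mol %) of the hand that gives 15, CH2Cl2, −78 to −40 °C
Reagents that add atoms: none
Why: Proposed new method: the cationic oxazaborolidine should bind the C19 carbonyl of the enol methacrylate, and the tethered 2‑silyloxydiene should add in an asynchronous, normal‑electron‑demand intramolecular Diels–Alder reaction (C2, the nucleophilic diene terminus, to C3; C5 to C4); the closest known reactions are oxazaborolidinium‑catalysed Diels–Alder additions of 2‑silyloxydienes to acrylate esters and thermal type 1 intramolecular Diels–Alder reactions of ester‑tethered 1,3,8‑nonatrienes. Ring A closes in the [4+2] mode and the five‑membered lactone closes through the three‑atom tether C6–O–C19 (fused, type 1 mode). The C4/C5 relation (C18 methyl cis to H‑5) is fixed by the tether, because the forming lactone holds three sp2 atoms (C6, O, C19), is nearly planar and can only be cis‑fused to ring A. The absolute sense (4S,5R) is set by the catalyst, which shields one face of the bound methacrylate. Site selectivity between the two dienes of the cross‑conjugated triene is needed and is secured because only the C2=C1–C10=C5 diene carries the tether at an outside (E) terminus one bond from C5, while the C7=C6–C5=C10 diene cannot be reached. Regiochemistry is matched electronically, the silyloxy carbon C1 ending para to C4.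

**Step 8**
Reactants: 15 (3Z,3aR,7aS)‑3‑[(3‑isopropyl‑2,4,5‑trimethoxyphenyl)methylidene]‑7a‑methyl‑5‑(triisopropylsilyloxy)‑3a,6,7,7a‑tetrahydro‑2‑benzofuran‑1(3H)‑one; 16 trimethyl orthoformate
Product: 19 (4S,5R)‑11,12,14‑trimethoxy‑1‑oxoicetexa‑6,8,10(20),11,13‑pentaen‑19,6‑olide, via keto acetal 17 (not isolated), via cyclized methyl ether 18 (not isolated)
Conditions: HC(OMe)3, BF3·OEt2, CH2Cl2, −78 °C; then TFA, 0 °C to rt
Reagents that add atoms: trimethyl orthoformate, COC(OC)OC
Why: Mukaiyama‑type addition of the silyl enol ether (C10) to the dimethoxycarbenium ion, acid‑mediated Z/E equilibration of the benzylidene lactone through the C7 benzylic cation, Friedel–Crafts attack of C9 (the only free arene position, ortho to a methoxy group) on the C20 oxocarbenium ion and E1 loss of methanol (Bradsher‑type cyclodehydration) should close ring B and place the double bond at C10=C20, the only position open because C20 enters at the enol‑ether carbon C10.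

**Step 9**
Reactants: 19 (4S,5R)‑11,12,14‑trimethoxy‑1‑oxoicetexa‑6,8,10(20),11,13‑pentaen‑19,6‑olide
Product: 20 (1R,4S,5R)‑1‑hydroxy‑11,12,14‑trimethoxyicetexa‑6,8,10(20),11,13‑pentaen‑19,6‑olide
Conditions: (S)‑Me‑CBS‑oxazaborolidine (20 mol %), catecholborane, toluene, −78 °C
Reagents that add atoms: none
Why: Corey–Bakshi–Shibata reduction under reagent control; the α‑substituted alkenyl arm (C10=C20) acts as the large group and the C2 methylene as the small one, so the (S)‑catalyst should give the 1R alcohol (OH cis to the lactone bridge), and catecholborane should spare the enol lactone.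

**Step 10**
Reactants: 20 (1R,4S,5R)‑1‑hydroxy‑11,12,14‑trimethoxyicetexa‑6,8,10(20),11,13‑pentaen‑19,6‑olide; 21 water
Product: 22 (1R,4S,5R)‑1‑hydroxy‑12‑methoxy‑11,14‑dioxoicetexa‑6,8,10(20),12‑tetraen‑19,6‑olide
Conditions: (NH4)2Ce(NO3)6, MeCN/H2O, 0 °C
Reagents that add atoms: water, O
Why: Oxidative demethylation by tetravalent cerium; the para‑related 11‑ and 14‑methoxy groups should give the p‑quinone while the 12‑methoxy group remains as a vinylogous ester.

**Step 11**
Reactants: 22 (1R,4S,5R)‑1‑hydroxy‑12‑methoxy‑11,14‑dioxoicetexa‑6,8,10(20),12‑tetraen‑19,6‑olide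
Product: 23 (1R,4S,5R)‑1,12‑dihydroxy‑11,14‑dioxoicetexa‑6,8,10(20),12‑tetraen‑19,6‑olide
Conditions: LiCl, DMF, 90 °C; then 1 M HCl
Reagents that add atoms: none
Why: SN2 dealkylation of the vinylogous methyl ester by chloride (Krapcho‑type), with the hydroxyquinone anion as leaving group; the non‑hydrolytic conditions should spare the enol lactone.

**Compound list**
1 | 1,2,4‑trimethoxybenzene | COc1ccc(OC)c(OC)c1 | starting material
2 | acetone | CC(C)=O | starting material
3 | 2‑(2,3,6‑trimethoxyphenyl)propan‑2‑ol | COc1ccc(OC)c(C(C)(C)O)c1OC | intermediate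
4 | 2‑isopropyl‑1,3,4‑trimethoxybenzene | COc1ccc(OC)c(C(C)C)c1OC | intermediate
5 | (5‑methylfuran‑2‑yl)methanol | Cc1ccc(CO)o1 | starting material
6 | 2‑methyl‑5‑[(3‑isopropyl‑2,4,5‑trimethoxyphenyl)methyl]furan | Cc1ccc(Cc2cc(OC)c(OC)c(C(C)C)c2OC)o1 | intermediate
7 | dioxygen | O=O | starting material
8 | 1‑methyl‑4‑[(3‑isopropyl‑2,4,5‑trimethoxyphenyl)methyl]‑2,3,7‑trioxabicyclo[2.2.1]hept‑5‑ene (racemic) | CC12OOC(Cc3cc(OC)c(OC)c(C(C)C)c3OC)(O1)C=C2 | intermediate (not isolated)
9 | (3Z)‑1‑(3‑isopropyl‑2,4,5‑trimethoxyphenyl)hex‑3‑ene‑2,5‑dione | CC(=O)/C=C\C(=O)Cc1cc(OC)c(OC)c(C(C)C)c1OC | intermediate (not isolated)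
10 | (3E)‑1‑(3‑isopropyl‑2,4,5‑trimethoxyphenyl)hex‑3‑ene‑2,5‑dione | CC(=O)/C=C/C(=O)Cc1cc(OC)c(OC)c(C(C)C)c1OC | intermediate
11 | methacryloyl chloride | CC(=C)C(Cl)=O | starting material
12 | (1Z,3E)‑1‑(3‑isopropyl‑2,4,5‑trimethoxyphenyl)‑5‑oxohexa‑1,3‑dien‑2‑yl 2‑methylprop‑2‑enoate | CC(=O)/C=C/C(/OC(=O)C(C)=C)=C/c1cc(OC)c(OC)c(C(C)C)c1OC | intermediate
13 | triisopropylsilyl triflate | CC(C)[Si](OS(=O)(=O)C(F)(F)F)(C(C)C)C(C)C | starting material
14 | (1Z,3E)‑1‑(3‑isopropyl‑2,4,5‑trimethoxyphenyl)‑5‑(triisopropylsilyloxy)hexa‑1,3,5‑trien‑2‑yl 2‑methylprop‑2‑enoate | C=C(O[Si](C(C)C)(C(C)C)C(C)C)/C=C/C(/OC(=O)C(C)=C)=C/c1cc(OC)c(OC)c(C(C)C)c1OC | intermediate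
15 | (3Z,3aR,7aS)‑3‑[(3‑isopropyl‑2,4,5‑trimethoxyphenyl)methylidene]‑7a‑methyl‑5‑(triisopropylsilyloxy)‑3a,6,7,7a‑tetrahydro‑2‑benzofuran‑1(3H)‑one | COc1c(C(C)C)c(OC)c(OC)cc1/C=C2\OC(=O)[C@@]3(C)CCC(O[Si](C(C)C)(C(C)C)C(C)C)=C[C@@H]23 | intermediate
16 | trimethyl orthoformate | COC(OC)OC | starting material
17 | (3Z,3aR,7aS)‑4‑(dimethoxymethyl)‑3‑[(3‑isopropyl‑2,4,5‑trimethoxyphenyl)methylidene]‑7a‑methylhexahydro‑2‑benzofuran‑1,5‑dione (C10 epimers) | COc1c(C(C)C)c(OC)c(OC)cc1/C=C2\OC(=O)[C@@]3(C)CCC(=O)C(C(OC)OC)[C@@H]23 | intermediate (not isolated)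
18 | (4S,5R)‑11,12,14,20‑tetramethoxy‑1‑oxoicetexa‑6,8,11,13‑tetraen‑19,6‑olide (C10/C20 epimers) | CC(C)c1c(OC)c(OC)c2c(C=C3OC(=O)[C@@]4(C)CCC(=O)C(C2OC)[C@@H]34)c1OC | intermediate (not isolated)
19 | (4S,5R)‑11,12,14‑trimethoxy‑1‑oxoicetexa‑6,8,10(20),11,13‑pentaen‑19,6‑olide | CC(C)c1c(OC)c(OC)c2c(C=C3OC(=O)[C@@]4(C)CCC(=O)C(=C2)[C@@H]34)c1OC | intermediate
20 | (1R,4S,5R)‑1‑hydroxy‑11,12,14‑trimethoxyicetexa‑6,8,10(20),11,13‑pentaen‑19,6‑olide | CC(C)c1c(OC)c(OC)c2c(C=C3OC(=O)[C@@]4(C)CC[C@@H](O)C(=C2)[C@@H]34)c1OC | intermediate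
21 | water | O | starting material
22 | (1R,4S,5R)‑1‑hydroxy‑12‑methoxy‑11,14‑dioxoicetexa‑6,8,10(20),12‑tetraen‑19,6‑olide | CC(C)C1=C(OC)C(=O)C2=C(C=C3OC(=O)[C@@]4(C)CC[C@@H](O)C(=C2)[C@@H]34)C1=O | intermediate
23 | (1R,4S,5R)‑1,12‑dihydroxy‑11,14‑dioxoicetexa‑6,8,10(20),12‑tetraen‑19,6‑olide | CC(C)C1=C(O)C(=O)C2=C(C=C3OC(=O)[C@@]4(C)CC[C@@H](O)C(=C2)[C@@H]34)C1=O | target

**Totals**
Total step count: 11. Longest linear sequence: 11 steps (from 1).

**Steps most likely to fail**

1. Step 7 (Proposed new method). The chiral acid may discriminate poorly between the faces of the bound enol methacrylate, or may strip the silyl enol ether before cycloaddition. Fallback with known chemistry, setting out from 14: a thermal intramolecular Diels–Alder reaction (toluene, trace BHT, 110 °C) should give the racemate, that is 15 together with its enantiomer, the (3aS,7aR)‑adduct F1. The racemate would be carried through the conditions of step 8, F1 passing through the enantiomeric keto acetal F2 and the enantiomeric cyclized methyl ether F3 to the (4R,5S)‑enone F4, formed alongside 19. Reduction under the conditions of step 9 would then act as a divergent reaction on the racemate: reagent control should turn 19 into 20 and F4 into the diastereomeric (1R,4R,5S)‑alcohol F5, which would be removed by chromatography. The route is rejoined at 20.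

2. Step 8. The Z‑benzylidene lactone may fail to equilibrate to the E isomer under acid, so that C9 cannot reach the C20 oxocarbenium ion and desilylation without annulation, or Prins‑type closure at C7, takes over. Fallback, setting out from 15: triplet‑sensitized irradiation (thioxanthone, 405 nm, MeCN) should give a photostationary Z/E mixture, from which the (3E)‑benzylidene lactone F6 would be separated and the Z isomer recycled. F6 would then be treated with HC(OMe)3/BF3·OEt2 and mild acid; the E‑configured keto acetal F7 is already shaped for ring closure and should pass through 18 to 19, where the route is rejoined.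

3. Step 11. Chloride at 90 °C may open the enol lactone or displace the methoxy group by addition–elimination instead of dealkylating it. Fallback, setting out from 20: the order of operations is changed so that the dealkylation is done at the arene stage. BCl3 (1 equiv, CH2Cl2, −78 °C) should cleave selectively the most hindered, chelating 12‑methyl ether (flanked by O11 and isopropyl) to give the 12‑phenol F8. Oxidative demethylation of F8 with (NH4)2Ce(NO3)6 in MeCN/H2O should then give the hydroxyquinone directly, rejoining the route at 23.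

**Further compounds**
F1 | step 7 | (3Z,3aS,7aR)‑enantiomer of 15 | COc1c(C(C)C)c(OC)c(OC)cc1/C=C2\OC(=O)[C@]3(C)CCC(O[Si](C(C)C)(C(C)C)C(C)C)=C[C@H]23
F2 | step 7 | (3aS,7aR)‑enantiomer of keto acetal 17 | COc1c(C(C)C)c(OC)c(OC)cc1/C=C2\OC(=O)[C@]3(C)CCC(=O)C(C(OC)OC)[C@H]23
F3 | step 7 | (4R,5S)‑enantiomer of cyclized methyl ether 18 | CC(C)c1c(OC)c(OC)c2c(C=C3OC(=O)[C@]4(C)CCC(=O)C(C2OC)[C@H]34)c1OC
F4 | step 7 | (4R,5S)‑11,12,14‑trimethoxy‑1‑oxoicetexa‑6,8,10(20),11,13‑pentaen‑19,6‑olide | CC(C)c1c(OC)c(OC)c2c(C=C3OC(=O)[C@]4(C)CCC(=O)C(=C2)[C@H]34)c1OC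
F5 | step 7 | (1R,4R,5S)‑1‑hydroxy‑11,12,14‑trimethoxyicetexa‑6,8,10(20),11,13‑pentaen‑19,6‑olide | CC(C)c1c(OC)c(OC)c2c(C=C3OC(=O)[C@]4(C)CC[C@@H](O)C(=C2)[C@H]34)c1OC
F6 | step 8 | (3E,3aR,7aS)‑benzylidene isomer of 15 | COc1c(C(C)C)c(OC)c(OC)cc1/C=C2/OC(=O)[C@@]3(C)CCC(O[Si](C(C)C)(C(C)C)C(C)C)=C[C@@H]23
F7 | step 8 | (3E,3aR,7aS)‑benzylidene isomer of keto acetal 17 | COc1c(C(C)C)c(OC)c(OC)cc1/C=C2/OC(=O)[C@@]3(C)CCC(=O)C(C(OC)OC)[C@@H]23
F8 | step 11 | (1R,4S,5R)‑1,12‑dihydroxy‑11,14‑dimethoxyicetexa‑6,8,10(20),11,13‑pentaen‑19,6‑olide | CC(C)c1c(O)c(OC)c2c(C=C3OC(=O)[C@@]4(C)CC[C@@H](O)C(=C2)[C@@H]34)c1OC
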